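At early times both earlier runs move fast, but their later readings separate two things.

| flask | Sbt | Rgt | remark | time |
|---|---|---|---|---|
| maple | 0.70 M | 0.90 M | run made earlier |  |
| larch | 1.1 M | 0.90 M | run made earlier |  |
| flask | 0.50 M | 0.900 M |  | 6.0 h |

| run | time / h | Sbt / % | Sbt.Rgt / % |
|---|---|---|---|
| maple | 1.33 | 25.1 | 27.6 |
| maple | 2.50 | 22.1 | 27.7 |
| maple | 4.00 | 18.7 | 27.6 |
| maple | 5.00 | 17.7 | 28.5 |
| larch | 0.417 | 44.6 | 20.9 |
| larch | 0.833 | 35.4 | 24.2 |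
| larch | 2.00 | 27.5 | 23.0 |
| larch | 5.00 | 17.7 | 23.1 |

(scatter of a reading: 0.5 percentage points)

- how much Sbt there is at 6.0 h, in percent of the Sbt charged
- how much Sbt.Rgt there is at 6.0 h, in percent of the Sbt charged
- how much Imd there is at 6.0 h, in percent of the Sbt charged
- how much Imd2 there is at 6.0 h, in percent of the Sbt charged

In the maple run Sbt is already down to 25.1% at 1.33 h, and Sbt.Rgt stands at 27.6%. After that Sbt.Rgt stays flat, reading 28.5% at 5.00 h, and in the larch run it reads 23.0% and then 23.1%. So the fast steps look over. But Sbt keeps falling, to 17.7% in maple and 17.7% in larch, while the Sbt.Rgt readings show no matching rise.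

The two tails show the order of that way. Taken as a fractional loss per hour, they differ: 0.0952 h⁻¹ in maple against 0.147 h⁻¹ in larch. But one over the Sbt concentration climbs at 0.648 M⁻¹ h⁻¹ in maple and 0.610 M⁻¹ h⁻¹ in larch, much the same. So the tail reads as second order in Sbt, and the mean of these readings, the tail slope, is 0.629 M⁻¹ h⁻¹.

The reckoning here, which is not the forecast's, gives the flask the maple share at 1.33 h, so 0.126 M of Sbt, and runs the tail to 6.0 h. That leaves 18.3%.

The forecast puts Sbt lower, at 4.5% (2% to 8%), with Sbt.Rgt 9.5%, Imd 2% and Imd2 84%: “The fast phase should end near 5% Sbt, 9% Sbt.Rgt and 86% Imd2”.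

The flask gives Sbt 14.5%, Sbt.Rgt 29.8%, Imd 12.5% and Imd2 31.5%.

    Rgt + Imd → Imd2 (k = 4.50 M⁻¹ h⁻¹)
    Rgt + Sbt.Rgt → Sdp2 (k = 0.170 M⁻¹ h⁻¹)
    Rgt + Sbt.Rgt → Imd2 (k = 0.950 M⁻¹ h⁻¹)
    Sbt + Rgt → Sbt.Rgt (k = 2.00 M⁻¹ h⁻¹)
    2 Sbt → Prd (k = 0.290 M⁻¹ h⁻¹)
    Rgt → Sdp (k = 0.870 h⁻¹)
    Sbt + Rgt → Imd (k = 1.80 M⁻¹ h⁻¹)

Rgt, the limiting reagent, is down to 0.419% of its charge at 3.00 h, when the flask holds 16.7% Sbt. The tail slope run from there gives 14.4% at 6.0 h, against 14.5% in the flask. For the neighbour charged with 2.0 M of Sbt, the reckoning from the maple share gives 10.1%, and that neighbour holds 11.5%.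

All runs stem from a simulated flask for an exercise; scatter was added.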